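**Plan**

1. Numbering used throughout: C1 lactone C=O, C2 CH2, C3 CH–OO, C4 C(CH3)–O(lactone), C5 ring CH2, C6 C(CH3)(chain)–OO, C7–C16 the decyl chain.
2. Retrosynthetic cuts, in order: ArO–Si; C8–C9 (cross-metathesis, then diimide); C6–C7 (allylation of a C6 peroxycarbenium ion); O–C3 of the 1,2-dioxane (oxa-Michael); C6–OO (ozonolysis in methanol); C2=C3 and lactone C1–O (Z-olefination/lactonisation); C5–C6 (epoxide opening).
3. Forward: the butenolide ring is built first on a chiral-pool tertiary carbinol, the 1,2-dioxane is closed second and last by addition of a C6 hydroperoxide to C3, and the aryl-decyl chain is then grown from C6.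
4. Enabling feature: C3 is the β-carbon of the α,β-unsaturated γ-lactone (C1=O, C2=C3) and sits on quaternary C4, which also carries the C5–C6–O–O–H arm, so the terminal peroxy oxygen reaches C3 through a six-membered transition state.
5. Stereochemistry: C4 comes from (S)-2-methylglycidol; C3 is relayed from C4 by the obligatory cis ring fusion in the key step; C6 is set by axial attack of allylsilane on the ring peroxycarbenium ion, on the face of the pseudoaxial C4–O bond.

Key step: step 5

Remark: compounds 1, 2, 5, 10, 12 and 13 are taken as purchased. The bicyclic compounds are named as 2,3,7-trioxabicyclo[4.3.0]nonan-8-ones (ring C1 = skeleton C3, ring C4 = skeleton C6, ring C6 = skeleton C4).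

**Route**

Step 1
Reactants: 1 (S)-2-methylglycidol; 2 isopropenylmagnesium bromide
Product: 3 (R)-2,4-dimethylpent-4-ene-1,2-diol
Conditions: 2 (2.5 equiv), CuI (10 mol %), THF, −30 → 0 °C; then H2O
Reagents that add atoms: none
Why: Copper-catalysed SN2 opening of the epoxide by the alkenyl Grignard reagent at the unsubstituted CH2 terminus (the first equivalent only deprotonates the hydroxyl, and the Payne rearrangement of this alkoxide is degenerate), so the quaternary carbinol carbon (future C4) is taken over untouched from the chiral pool.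

Step 2
Reactants: 3 (R)-2,4-dimethylpent-4-ene-1,2-diol
Product: 4 (R)-2-hydroxy-2,4-dimethylpent-4-enal
Conditions: IBX (1.5 equiv), EtOAc, 75 °C; filtered, used as a concentrated solution
Reagents that add atoms: none
Why: IBX oxidation of the primary alcohol of a 1,2-diol to the α-hydroxy aldehyde proceeds without glycol cleavage, the tertiary alcohol cannot be oxidised, and the α-carbon bears no hydrogen, so C4 cannot epimerise.

Step 3
Reactants: 4 (R)-2-hydroxy-2,4-dimethylpent-4-enal; 5 methyl bis(2,2,2-trifluoroethyl)phosphonoacetate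
Product: 7 (R)-5-methyl-5-(2-methylprop-2-en-1-yl)furan-2(5H)-one, via Z-hydroxy enoate 6 (not isolated)
Conditions: 5, KHMDS, 18-crown-6, THF, −78 °C → rt; then TsOH (cat.), CH2Cl2, rt
Reagents that add atoms: none
Why: The Still–Gennari Z-selective Horner–Wadsworth–Emmons olefination places the ester cis to the tertiary hydroxyl, and the Z-γ-hydroxy enoate lactonises to the butenolide by acyl substitution with loss of methanol; C4 is not touched.

Step 4
Reactants: 7 (R)-5-methyl-5-(2-methylprop-2-en-1-yl)furan-2(5H)-one
Product: 8 (5R)-5-(2-hydroperoxy-2-methoxypropyl)-5-methylfuran-2(5H)-one (both epimers at the peroxyketal carbon)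
Conditions: O3, CH2Cl2/MeOH 4:1, −78 °C (Sudan Red 7B end point); N2 purge; concentrated below 20 °C
Reagents that add atoms: ozone [O-][O+]=O; methanol CO
Why: In this Criegee ozonolysis the electron-rich 1,1-disubstituted alkene should react far faster than the electron-poor butenolide C2=C3 bond, the primary ozonide fragments to formaldehyde and the more substituted carbonyl oxide, and methanol traps the latter as the α-methoxy hydroperoxide; the peroxyketal centre C6 forms as both epimers, which is of no consequence because it is ionised in step 6.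

Step 5
Reactants: 8 (5R)-5-(2-hydroperoxy-2-methoxypropyl)-5-methylfuran-2(5H)-one
Product: 9 (1R,6R)-4-methoxy-4,6-dimethyl-2,3,7-trioxabicyclo[4.3.0]nonan-8-one (both epimers at ring C4)
Conditions: Et2NH (0.5 equiv), CF3CH2OH, 0 °C → rt
Reagents that add atoms: none
Why: Diethylamine in trifluoroethanol converts the hydroperoxide into its hydrogen-bonded peroxy anion, which adds in conjugate fashion to C3, the β-carbon of the butenolide, and the lactone enolate is protonated at C2 by the solvent. The closest known reaction type is the amine-mediated intramolecular oxa-Michael addition of hydroperoxides, α-alkoxy hydroperoxides included, to enoates and butenolides to give 1,2-dioxanes. The 1,2-dioxane closes in the 6-exo-trig mode, with the C2=C3 bond outside the new ring, and since the lactone is already in place this is the last ring of the skeleton. The new stereocentre C3 is controlled by C4: the C5–C6–O–O tether is anchored on quaternary C4 and can reach C3 only on the face of the planar butenolide that carries C5, so the ring fusion must be cis and C3 becomes R. The step needs 1,4- over 1,2-addition and peroxide over amine addition; the soft peroxy nucleophile, the reversibility of aza-Michael addition and the weakly acidic, non-nucleophilic solvent, which disfavours base-induced O–O cleavage, should secure this. Both C6 epimers of 8 cyclise and both epimers of 9 are carried on, because C6 is made planar again in step 6.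

Step 6
Reactants: 9 (1R,6R)-4-methoxy-4,6-dimethyl-2,3,7-trioxabicyclo[4.3.0]nonan-8-one; 10 allyltrimethylsilane
Product: 11 (1R,4S,6R)-4-allyl-4,6-dimethyl-2,3,7-trioxabicyclo[4.3.0]nonan-8-one
Conditions: 10 (3 equiv), TiCl4 (1.1 equiv), CH2Cl2, −78 °C; aq. NaHCO3
Reagents that add atoms: none
Why: In this Hosomi–Sakurai-type allylation TiCl4 ionises the exocyclic methoxy group of either epimer to the same ring peroxycarbenium ion, whose favoured half-chair (C4–O pseudoaxial, C4-methyl pseudoequatorial) should be attacked by the allylsilane along the axial, chair-forming trajectory on the face of the C4–O bond, because the corresponding attack on the other face would meet a syn-axial C4 methyl group; the allyl group should therefore enter cis to the lactone oxygen and set C6 as required (the lactone carbonyl is held anti to C4 by the five-membered ring and cannot participate).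

Step 7
Reactants: 12 (4-bromophenoxy)(tert-butyl)dimethylsilane; 13 9-bromonon-1-ene
Product: 15 tert-butyldimethyl[4-(non-8-en-1-yl)phenoxy]silane, via aryl Grignard reagent 14 (not isolated)
Conditions: Mg, THF, 50 °C; then 13, Li2CuCl4 (3 mol %), THF/NMP, 0 °C → rt
Reagents that add atoms: none
Why: Kochi-type copper-catalysed coupling of an aryl Grignard reagent with a primary alkyl bromide; the aryl silyl ether and the remote terminal alkene are inert under these conditions.

Step 8
Reactants: 11 (1R,4S,6R)-4-allyl-4,6-dimethyl-2,3,7-trioxabicyclo[4.3.0]nonan-8-one; 15 tert-butyldimethyl[4-(non-8-en-1-yl)phenoxy]silane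
Product: 16 (1R,4S,6R)-4-[10-(4-{[tert-butyl(dimethyl)silyl]oxy}phenyl)dec-2-en-1-yl]-4,6-dimethyl-2,3,7-trioxabicyclo[4.3.0]nonan-8-one (E/Z mixture)
Conditions: 15 (3 equiv), Hoveyda–Grubbs II (5 mol %), CH2Cl2, 40 °C
Reagents that add atoms: none
Why: Olefin cross-metathesis of two monosubstituted alkenes with a phosphine-free ruthenium alkylidene, driven by loss of ethylene and an excess of the cheap partner; dialkyl peroxides and lactones are tolerated by such catalysts, and the alkene geometry is irrelevant because the double bond is reduced next.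

Step 9
Reactants: 16 (1R,4S,6R)-4-[10-(4-{[tert-butyl(dimethyl)silyl]oxy}phenyl)dec-2-en-1-yl]-4,6-dimethyl-2,3,7-trioxabicyclo[4.3.0]nonan-8-one
Product: 17 (1R,4S,6R)-4-[10-(4-{[tert-butyl(dimethyl)silyl]oxy}phenyl)decyl]-4,6-dimethyl-2,3,7-trioxabicyclo[4.3.0]nonan-8-one
Conditions: KO2CN=NCO2K, AcOH, MeOH/CH2Cl2, 0 °C → rt
Reagents that add atoms: none
Why: Diimide reduction transfers H2 in a concerted syn fashion to the unpolarised C=C bond and leaves the O–O bond, the arene and the lactone alone, which catalytic hydrogenation would not.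

Step 10
Reactants: 17 (1R,4S,6R)-4-[10-(4-{[tert-butyl(dimethyl)silyl]oxy}phenyl)decyl]-4,6-dimethyl-2,3,7-trioxabicyclo[4.3.0]nonan-8-one
Product: 18 plakortolide S, (1R,4S,6R)-4-[10-(4-hydroxyphenyl)decyl]-4,6-dimethyl-2,3,7-trioxabicyclo[4.3.0]nonan-8-one
Conditions: HF·pyridine, THF, 0 °C → rt
Reagents that add atoms: none
Why: Fluoride-driven cleavage of the aryl silyl ether under mildly acidic conditions, chosen because the peroxy lactone is stable to acid but labile to base; no stereocentre is touched.

**Compound list**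

1 | (S)-2-methylglycidol, (S)-(2-methyloxiran-2-yl)methanol | C[C@]1(CO)CO1 | starting material
2 | isopropenylmagnesium bromide | C=C(C)[Mg]Br | starting material
3 | (R)-2,4-dimethylpent-4-ene-1,2-diol | C=C(C)C[C@@](C)(O)CO | intermediate
4 | (R)-2-hydroxy-2,4-dimethylpent-4-enal | C=C(C)C[C@@](C)(O)C=O | intermediate
5 | methyl bis(2,2,2-trifluoroethyl)phosphonoacetate | COC(=O)CP(=O)(OCC(F)(F)F)OCC(F)(F)F | starting material
6 | methyl (2Z,4R)-4-hydroxy-4,6-dimethylhepta-2,6-dienoate | C=C(C)C[C@@](C)(O)/C=C\C(=O)OC | intermediate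
7 | (R)-5-methyl-5-(2-methylprop-2-en-1-yl)furan-2(5H)-one | C=C(C)C[C@@]1(C)OC(=O)C=C1 | intermediate
8 | (5R)-5-(2-hydroperoxy-2-methoxypropyl)-5-methylfuran-2(5H)-one, both epimers at the peroxyketal carbon | COC(C)(OO)C[C@@]1(C)OC(=O)C=C1 | intermediate
9 | (1R,6R)-4-methoxy-4,6-dimethyl-2,3,7-trioxabicyclo[4.3.0]nonan-8-one, both epimers at ring C4 | COC1(C)C[C@@]2(C)OC(=O)C[C@H]2OO1 | intermediate
10 | allyltrimethylsilane | C=CC[Si](C)(C)C | starting material
11 | (1R,4S,6R)-4-allyl-4,6-dimethyl-2,3,7-trioxabicyclo[4.3.0]nonan-8-one | C[C@]1(CC=C)C[C@@]2(C)OC(=O)C[C@H]2OO1 | intermediate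
12 | (4-bromophenoxy)(tert-butyl)dimethylsilane | Brc1ccc(O[Si](C)(C)C(C)(C)C)cc1 | starting material
13 | 9-bromonon-1-ene | C=CCCCCCCCBr | starting material
14 | (4-{[tert-butyl(dimethyl)silyl]oxy}phenyl)magnesium bromide | Br[Mg]c1ccc(O[Si](C)(C)C(C)(C)C)cc1 | intermediate
15 | tert-butyldimethyl[4-(non-8-en-1-yl)phenoxy]silane | C=CCCCCCCCc1ccc(O[Si](C)(C)C(C)(C)C)cc1 | intermediate
16 | (1R,4S,6R)-4-[10-(4-{[tert-butyl(dimethyl)silyl]oxy}phenyl)dec-2-en-1-yl]-4,6-dimethyl-2,3,7-trioxabicyclo[4.3.0]nonan-8-one, E/Z mixture | C[C@]1(CC=CCCCCCCCc2ccc(O[Si](C)(C)C(C)(C)C)cc2)C[C@@]2(C)OC(=O)C[C@H]2OO1 | intermediate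
17 | (1R,4S,6R)-4-[10-(4-{[tert-butyl(dimethyl)silyl]oxy}phenyl)decyl]-4,6-dimethyl-2,3,7-trioxabicyclo[4.3.0]nonan-8-one | C[C@]1(CCCCCCCCCCc2ccc(O[Si](C)(C)C(C)(C)C)cc2)C[C@@]2(C)OC(=O)C[C@H]2OO1 | intermediate
18 | plakortolide S, (1R,4S,6R)-4-[10-(4-hydroxyphenyl)decyl]-4,6-dimethyl-2,3,7-trioxabicyclo[4.3.0]nonan-8-one | C[C@]1(CCCCCCCCCCc2ccc(O)cc2)C[C@@]2(C)OC(=O)C[C@H]2OO1 | target

**Step count**

Total step count: 10. Longest linear sequence: 9 (steps 1–6 and 8–10); step 7 is the side branch.

**Steps most likely to fail**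

Step 6. What may go wrong: poor facial selectivity in the attack of the allylsilane on the ring peroxycarbenium ion, or Lewis-acid-triggered heterolysis of the O–O bond (Criegee/Hock-type fragmentation) and endocyclic ionisation that opens the dioxane. The fallback brings the chain in before any peroxide exists; it sets out from 7 and comes back at 18. Butenolide 7 is cross-metathesised (Hoveyda–Grubbs II, CH2Cl2, 40 °C) with tert-butyldimethyl[4-(undec-10-en-1-yl)phenoxy]silane F1, prepared from Grignard reagent 14 and purchased 11-bromoundec-1-ene under the conditions of step 7. This should give the trisubstituted alkene (R)-5-methyl-5-[2-methyl-12-(4-{[tert-butyl(dimethyl)silyl]oxy}phenyl)dodec-2-en-1-yl]furan-2(5H)-one F2, whose geometry is immaterial. Mukaiyama–Isayama hydroperoxysilylation (Co(thd)2 cat., O2, Et3SiH, ClCH2CH2Cl, rt) should then place the peroxide on C6 and give (5R)-5-methyl-5-[2-methyl-2-(triethylsilylperoxy)-12-(4-{[tert-butyl(dimethyl)silyl]oxy}phenyl)dodecyl]furan-2(5H)-one F3 as both C6 epimers. Bu4NF (THF, 0 °C) removes both silyl groups, and the peroxy anion set free closes the dioxane by the same 6-exo oxa-Michael addition. This should give 18 together with its C6 epimer (1R,4R,6R)-4-[10-(4-hydroxyphenyl)decyl]-4,6-dimethyl-2,3,7-trioxabicyclo[4.3.0]nonan-8-one F4, from which it would have to be separated by chromatography; C6 is not controlled on this path.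

Step 5. What may go wrong: the weakly nucleophilic α-methoxy hydroperoxide may collapse to the methyl ketone (loss of methanol and hydrogen peroxide) or suffer base-induced O–O cleavage faster than it adds, and the conjugate addition may revert (retro-Michael). The fallback delivers the peroxide from hydrogen peroxide to a ketone, so that collapse to the ketone is no longer a loss; it sets out from 7 and comes back at 9. Ozonolysis of 7 with reductive work-up (O3, CH2Cl2, −78 °C; Me2S) should give (R)-5-methyl-5-(2-oxopropyl)furan-2(5H)-one F5. With excess ethereal H2O2 and catalytic Et2NH in CF3CH2OH the ketone equilibrates with its hydroperoxy hemiketal, which is trapped by the butenolide to give the cyclic peroxy hemiketal (1R,6R)-4-hydroxy-4,6-dimethyl-2,3,7-trioxabicyclo[4.3.0]nonan-8-one F6. Acid-catalysed exchange (MeOH, camphorsulfonic acid cat., rt) then turns F6 into 9.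

Step 8. What may go wrong: redox decomposition of the peroxide by ruthenium species, or stalled turnover at the hindered homoallylic alkene so that homodimerisation of 15 takes over. The fallback replaces metathesis by olefination; it sets out from 11 and comes back at 16. Ozonolysis of the allyl group (O3, CH2Cl2, −78 °C; Me2S) should give 2-[(1R,4R,6R)-4,6-dimethyl-8-oxo-2,3,7-trioxabicyclo[4.3.0]nonan-4-yl]acetaldehyde F7. Grignard reagent 14 and purchased 1,8-dibromooctane (excess, Li2CuCl4 cat.) give [4-(8-bromooctyl)phenoxy](tert-butyl)dimethylsilane F8, which with PPh3 (MeCN, reflux) gives [8-(4-{[tert-butyl(dimethyl)silyl]oxy}phenyl)octyl]triphenylphosphonium bromide F9. The salt-free ylide from F9 (NaHMDS, THF, −78 °C, to keep enolisation and β-elimination of the peroxide from F7 slow) and F7 should give the Z isomer of 16, which is reduced in step 9 like the E/Z mixture.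

**Further compounds**

F1 | step 6 | tert-butyldimethyl[4-(undec-10-en-1-yl)phenoxy]silane | C=CCCCCCCCCCc1ccc(O[Si](C)(C)C(C)(C)C)cc1
F2 | step 6 | (R)-5-methyl-5-[2-methyl-12-(4-{[tert-butyl(dimethyl)silyl]oxy}phenyl)dodec-2-en-1-yl]furan-2(5H)-one, E/Z mixture | CC(=CCCCCCCCCCc1ccc(O[Si](C)(C)C(C)(C)C)cc1)C[C@@]1(C)OC(=O)C=C1
F3 | step 6 | (5R)-5-methyl-5-[2-methyl-2-(triethylsilylperoxy)-12-(4-{[tert-butyl(dimethyl)silyl]oxy}phenyl)dodecyl]furan-2(5H)-one, both C6 epimers | CC[Si](CC)(CC)OOC(C)(CCCCCCCCCCc1ccc(O[Si](C)(C)C(C)(C)C)cc1)C[C@@]1(C)OC(=O)C=C1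
F4 | step 6 | (1R,4R,6R)-4-[10-(4-hydroxyphenyl)decyl]-4,6-dimethyl-2,3,7-trioxabicyclo[4.3.0]nonan-8-one (C6 epimer of 18) | C[C@@]1(CCCCCCCCCCc2ccc(O)cc2)C[C@@]2(C)OC(=O)C[C@H]2OO1
F5 | step 5 | (R)-5-methyl-5-(2-oxopropyl)furan-2(5H)-one | CC(=O)C[C@@]1(C)OC(=O)C=C1
F6 | step 5 | (1R,6R)-4-hydroxy-4,6-dimethyl-2,3,7-trioxabicyclo[4.3.0]nonan-8-one, both epimers at ring C4 | CC1(O)C[C@@]2(C)OC(=O)C[C@H]2OO1
F7 | step 8 | 2-[(1R,4R,6R)-4,6-dimethyl-8-oxo-2,3,7-trioxabicyclo[4.3.0]nonan-4-yl]acetaldehyde | C[C@]1(CC=O)C[C@@]2(C)OC(=O)C[C@H]2OO1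
F8 | step 8 | [4-(8-bromooctyl)phenoxy](tert-butyl)dimethylsilane | BrCCCCCCCCc1ccc(O[Si](C)(C)C(C)(C)C)cc1
F9 | step 8 | [8-(4-{[tert-butyl(dimethyl)silyl]oxy}phenyl)octyl]triphenylphosphonium bromide | [Br-].c1ccc(cc1)[P+](CCCCCCCCc1ccc(O[Si](C)(C)C(C)(C)C)cc1)(c1ccccc1)c1ccccc1
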